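**Strategy.** The dihydrofuran ring (O1, C2, C3, C3a, C7a) with its C2 isopropenyl group is disconnected to a 2,2-dimethylchroman: C2, C3 and the three isopropenyl carbons form an isoprene unit whose ether oxygen O1 can sit on either of two neighbouring carbons. In the key step the C3 triflate of a trans-3-hydroxy-4-acyloxy-2,2-dimethylchroman ionises with participation of the ring oxygen; O1 shifts from CMe2 to the neighbouring carbon with inversion and CMe2 is extruded as the isopropenyl group, which sets C2 and the trans C2/C3 relationship at once. The precursor arises from Jacobsen epoxidation of silyl-protected eupatoriochromene and opening of the epoxide by the intact (Z)-acid.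

Key step: step 8

Assumption: 2,2-dimethylchroman-7-ol (1) is taken as a catalogue compound; chroman and benzofuran atoms carry their usual ring numbers.

**Step 1**
Reactants: 1 2,2-dimethylchroman-7-ol
Product: 2 1-(7-hydroxy-2,2-dimethylchroman-6-yl)ethan-1-one
Conditions: AcOH, BF3·OEt2, 90 °C; aq. NaHCO3 work-up
Reagents that add atoms: acetic acid CC(=O)O
Why: Friedel–Crafts (Nencki-type) C-acetylation; C6, ortho to the hydroxyl and para to the ring oxygen, is the most activated unhindered site, C8 between the two oxygens is shielded, and the BF2 chelate of the product stops a second acylation.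

**Step 2**
Reactants: 2 1-(7-hydroxy-2,2-dimethylchroman-6-yl)ethan-1-one
Product: 3 1-(7-hydroxy-2,2-dimethyl-2H-chromen-6-yl)ethan-1-one (eupatoriochromene)
Conditions: DDQ, 1,4-dioxane, reflux
Reagents that add atoms: none
Why: DDQ dehydrogenation of a 2,2-dimethylchroman: hydride abstraction from benzylic C4, assisted by the para hydroxyl and the ortho ring oxygen, then loss of H3 gives the 2H-chromene, and the quaternary C2 prevents over-oxidation.

**Step 3**
Reactants: 3 eupatoriochromene
Product: 4 1-[2,2-dimethyl-7-(triisopropylsilyloxy)-2H-chromen-6-yl]ethan-1-one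
Conditions: TIPSOTf, 2,6-lutidine, CH2Cl2, 0 °C
Reagents that add atoms: triisopropylsilyl triflate CC(C)[Si](OS(=O)(=O)C(F)(F)F)(C(C)C)C(C)C
Why: Silyl triflate/hindered base silylation of the hydrogen-bonded phenol; the bulky TIPS ether shields the phenol from the oxidant and from Tf2O and is later removed with fluoride.

**Step 4**
Reactants: 4 TIPS-protected chromene
Product: 5 1-[(3R,4R)-3,4-epoxy-2,2-dimethyl-7-(triisopropylsilyloxy)chroman-6-yl]ethan-1-one
Conditions: (R,R)-Jacobsen Mn(salen)Cl (5 mol %), NMO, mCPBA, CH2Cl2, −78 °C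
Reagents that add atoms: 3-chloroperbenzoic acid OOC(=O)c1cccc(Cl)c1
Why: Jacobsen–Katsuki epoxidation, for which 2,2-dimethylchromenes are model substrates; the (R,R)-salen manganese oxo species transfers oxygen to one face of the cis alkene (catalyst control) and should set C3 and C4 as (3R,4R) with high enantioselectivity, while the low temperature spares the acetyl group and the silyl ether.

**Step 5**
Reactants: 6 3-methylfuran-2(5H)-one
Product: 9 4-methoxybenzyl (Z)-4-acetoxy-2-methylbut-2-enoate, via potassium hydroxy-enoate salt 7 (not isolated), via PMB hydroxy-enoate 8 (not isolated)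
Conditions: KOH (1.0 equiv), H2O/THF, 0 °C, evaporate; PMBCl, Bu4NI (cat.), DMF, rt; Ac2O, pyridine, DMAP (cat.), 0 °C
Reagents that add atoms: potassium hydroxide [K+].[OH-]; 4-methoxybenzyl chloride COc1ccc(CCl)cc1; acetic anhydride CC(=O)OC(C)=O
Why: Saponification opens the butenolide to the hydroxy carboxylate with the Z geometry dictated by the ring; SN2 O-alkylation of the carboxylate and immediate DMAP-catalysed acetylation cap both ends before relactonisation, and no operation activates the acyl group, so the alkene cannot isomerise.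

**Step 6**
Reactants: 9 4-methoxybenzyl (Z)-4-acetoxy-2-methylbut-2-enoate
Product: 10 (Z)-4-acetoxy-2-methylbut-2-enoic acid
Conditions: TFA, anisole, CH2Cl2, 0 °C
Reagents that add atoms: none
Why: Acidolysis of the 4-methoxybenzyl ester through the stabilised benzylic cation, which anisole traps by Friedel–Crafts alkylation; the primary acetate and the Z-enoic acid are stable to cold TFA.

**Step 7**
Reactants: 5 (3R,4R)-epoxide and 10 (Z)-4-acetoxy-2-methylbut-2-enoic acid
Product: 11 (3R,4S)-6-acetyl-3-hydroxy-2,2-dimethyl-7-(triisopropylsilyloxy)chroman-4-yl (Z)-4-acetoxy-2-methylbut-2-enoate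
Conditions: 10 (1.5 equiv), i-Pr2NEt (0.2 equiv), MeCN, 40 °C
Reagents that add atoms: none
Why: Base-catalysed SN2 opening of the epoxide by the carboxylate at benzylic C4 (C3 is shielded by the gem-dimethyl group) with inversion should give the trans-(3R,4S) hydroxy ester; the acid reacts as an oxygen nucleophile without acyl activation, so the Z double bond is not at risk, and the excess acid protonates the C3 alkoxide before it can take over the acyl group.

**Step 8**
Reactants: 11 trans-hydroxy ester
Product: 14 (2R,3S)-5-acetyl-2-(prop-1-en-2-yl)-6-(triisopropylsilyloxy)-2,3-dihydro-1-benzofuran-3-yl (Z)-4-acetoxy-2-methylbut-2-enoate, via C3 triflate 12 (not isolated), via bridged oxiranium triflate 13 (not isolated)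
Conditions: Tf2O (1.2 equiv), 2,6-lutidine (3 equiv), CH2Cl2, −40 °C to rt
Reagents that add atoms: none
Why: Tf2O converts the hindered C3 hydroxyl into triflate 12, whose equatorial C3–O bond in the favoured trans-diequatorial half-chair is antiperiplanar to the ring O1–C2 bond, so that O1 displaces triflate from the rear to give the bridged oxiranium ion 13, which then opens at its tertiary carbon with loss of a methyl proton to the hindered base, and the CMe2 carbon leaves the ring as the isopropenyl group. The closest known reaction type is the stereospecific ring contraction of β-sulfonyloxy cyclic ethers by ring-oxygen participation, as in pyranoside 2-triflates and 3-sulfonyloxy-2,2-dimethylchromans. The new O1–C bond closes the three-membered oxiranium ring (3-exo-tet) and by the same event the five-membered dihydrofuran ring (5-exo-tet along the O1–C8a–C4a–C4 tether). The only new stereocentre, C2 of the dihydrobenzofuran, arises by inversion of chroman C3 (substrate control, SN2-type 1,2-shift), while chroman C4 is untouched and becomes C3, so the trans-(3R,4S) precursor should give the trans-(2R,3S) product. The step needs migration of O1 in preference to participation by the C4 ester carbonyl, aryl shift, E2 towards C4 and Zaitsev elimination; the diequatorial conformer places neither the ester oxygen nor H4 anti to the leaving group, an aryl shift would leave a cation on an acyloxy-bearing carbon, and only the methyl hydrogens can reach the anti alignment to the breaking C–O bond of 13.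

**Step 9**
Reactants: 14 silyl-protected dihydrobenzofuran ester
Product: 15 (2R,3S)-5-acetyl-6-hydroxy-2-(prop-1-en-2-yl)-2,3-dihydro-1-benzofuran-3-yl (Z)-4-acetoxy-2-methylbut-2-enoate (CNP0273504.1)
Conditions: TBAF, AcOH (1:1.2), THF, 0 °C
Reagents that add atoms: none
Why: Fluoride attacks silicon of the aryl silyl ether, which is activated by the ortho acetyl group; acetic acid buffers the phenoxide at once, so the benzylic ester para to it, the allylic acetate and the Z-enoate should survive.

**Compound list**
1 | 2,2-dimethylchroman-7-ol | CC1(C)CCc2ccc(O)cc2O1 | starting material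
2 | 1-(7-hydroxy-2,2-dimethylchroman-6-yl)ethan-1-one | CC(=O)c1cc2CCC(C)(C)Oc2cc1O | intermediate
3 | 1-(7-hydroxy-2,2-dimethyl-2H-chromen-6-yl)ethan-1-one (eupatoriochromene) | CC(=O)c1cc2C=CC(C)(C)Oc2cc1O | intermediate
4 | 1-[2,2-dimethyl-7-(triisopropylsilyloxy)-2H-chromen-6-yl]ethan-1-one | CC(=O)c1cc2C=CC(C)(C)Oc2cc1O[Si](C(C)C)(C(C)C)C(C)C | intermediate
5 | 1-[(3R,4R)-3,4-epoxy-2,2-dimethyl-7-(triisopropylsilyloxy)chroman-6-yl]ethan-1-one | CC(=O)c1cc2[C@H]3O[C@H]3C(C)(C)Oc2cc1O[Si](C(C)C)(C(C)C)C(C)C | intermediate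
6 | 3-methylfuran-2(5H)-one | CC1=CCOC1=O | starting material
7 | potassium (Z)-4-hydroxy-2-methylbut-2-enoate | [K+].[O-]C(=O)/C(C)=C\CO | intermediate
8 | 4-methoxybenzyl (Z)-4-hydroxy-2-methylbut-2-enoate | COc1ccc(COC(=O)/C(C)=C\CO)cc1 | intermediate
9 | 4-methoxybenzyl (Z)-4-acetoxy-2-methylbut-2-enoate | COc1ccc(COC(=O)/C(C)=C\COC(C)=O)cc1 | intermediate
10 | (Z)-4-acetoxy-2-methylbut-2-enoic acid | OC(=O)/C(C)=C\COC(C)=O | intermediate
11 | (3R,4S)-6-acetyl-3-hydroxy-2,2-dimethyl-7-(triisopropylsilyloxy)chroman-4-yl (Z)-4-acetoxy-2-methylbut-2-enoate | CC(=O)c1cc2[C@H](OC(=O)/C(C)=C\COC(C)=O)[C@@H](O)C(C)(C)Oc2cc1O[Si](C(C)C)(C(C)C)C(C)C | intermediate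
12 | (3R,4S)-6-acetyl-2,2-dimethyl-3-(trifluoromethylsulfonyloxy)-7-(triisopropylsilyloxy)chroman-4-yl (Z)-4-acetoxy-2-methylbut-2-enoate | CC(=O)c1cc2[C@H](OC(=O)/C(C)=C\COC(C)=O)[C@@H](OS(=O)(=O)C(F)(F)F)C(C)(C)Oc2cc1O[Si](C(C)C)(C(C)C)C(C)C | intermediate
13 | bridged O-aryl oxiranium triflate (O1 bonded to C8a, CMe2 and the former C3; the former C4 still carries the ester) | CC(=O)c1cc2[C@H](OC(=O)/C(C)=C\COC(C)=O)[C@@H]3[O+](c2cc1O[Si](C(C)C)(C(C)C)C(C)C)C3(C)C.[O-]S(=O)(=O)C(F)(F)F | intermediate
14 | (2R,3S)-5-acetyl-2-(prop-1-en-2-yl)-6-(triisopropylsilyloxy)-2,3-dihydro-1-benzofuran-3-yl (Z)-4-acetoxy-2-methylbut-2-enoate | C=C(C)[C@H]1Oc2cc(O[Si](C(C)C)(C(C)C)C(C)C)c(C(C)=O)cc2[C@@H]1OC(=O)/C(C)=C\COC(C)=O | intermediate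
15 | (2R,3S)-5-acetyl-6-hydroxy-2-(prop-1-en-2-yl)-2,3-dihydro-1-benzofuran-3-yl (Z)-4-acetoxy-2-methylbut-2-enoate | C=C(C)[C@H]1Oc2cc(O)c(C(C)=O)cc2[C@@H]1OC(=O)/C(C)=C\COC(C)=O | target

**Step count.** Total: 9 steps. Longest linear sequence: 7 steps (steps 1–4 and 7–9 from 1); the acid branch (steps 5 and 6) is convergent.

**Steps most likely to fail**

Step 8 (key step). What may go wrong: the C4 ester carbonyl instead of O1 intercepts the positive charge developing at C3 (acyloxonium formation and acyl shift), or the migration is slow because O1 is conjugated to the para acetyl group, so that decomposition of the triflate takes over. Fallback: the esterification is moved behind the ring contraction, so that a non-participating silyl ether sits on C4. It sets out from 5. Acid-catalysed hydration (cat. HClO4, THF/H2O, 0 °C) should give the trans-diol 1-[(3R,4S)-3,4-dihydroxy-2,2-dimethyl-7-(triisopropylsilyloxy)chroman-6-yl]ethan-1-one F1. TBSCl/imidazole in DMF at 0 °C should silylate the more accessible benzylic hydroxyl to give 1-[(3R,4S)-4-(tert-butyldimethylsilyloxy)-3-hydroxy-2,2-dimethyl-7-(triisopropylsilyloxy)chroman-6-yl]ethan-1-one F2. Tf2O/2,6-lutidine then effects the same oxygen shift to 1-[(2R,3S)-3-(tert-butyldimethylsilyloxy)-2-(prop-1-en-2-yl)-6-(triisopropylsilyloxy)-2,3-dihydro-1-benzofuran-5-yl]ethan-1-one F3. HF·pyridine in THF/pyridine at 0 °C should cleave the alkyl silyl ether before the aryl one and give 1-[(2R,3S)-3-hydroxy-2-(prop-1-en-2-yl)-6-(triisopropylsilyloxy)-2,3-dihydro-1-benzofuran-5-yl]ethan-1-one F4. Yamaguchi esterification with 10 (2,4,6-trichlorobenzoyl chloride, Et3N; then F4, DMAP, toluene, 0 °C) comes back to the route at 14.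

Step 7. What may go wrong: slow opening by the weakly nucleophilic carboxylate, during which the aryl silyl ether is cleaved by carboxylate, the acyl group shifts from O4 to O3, or ionisation at C4 erodes the trans selectivity. Fallback: oxygen is placed on C4 first and the acid is attached afterwards by acylation. It sets out from 5. Hydration under acidic, non-nucleophilic conditions (cat. HClO4, THF/H2O, 0 °C) should give the trans-diol 1-[(3R,4S)-3,4-dihydroxy-2,2-dimethyl-7-(triisopropylsilyloxy)chroman-6-yl]ethan-1-one F5 (the same compound as F1). Acylation of its more accessible benzylic hydroxyl with the mixed anhydride of 10 (2,4,6-trichlorobenzoyl chloride, Et3N; then F5, cat. DMAP, toluene, −20 °C) comes back to the route at 11.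

Step 5. What may go wrong: relactonisation of the hydroxy carboxylate or of the hydroxy ester back to the butenolide before alkylation and acetylation are complete, and competing benzylation of the free hydroxyl. Fallback: the hydroxyl is held as a silyl ether while the ester is made. It sets out from 6. Saponification as before, then TBSCl/imidazole in DMF should give tert-butyldimethylsilyl (Z)-4-(tert-butyldimethylsilyloxy)-2-methylbut-2-enoate F6. Its silyl ester is cleaved with K2CO3 in aqueous MeOH to (Z)-4-(tert-butyldimethylsilyloxy)-2-methylbut-2-enoic acid F7. PMBCl/K2CO3 in DMF gives 4-methoxybenzyl (Z)-4-(tert-butyldimethylsilyloxy)-2-methylbut-2-enoate F8. HF·pyridine in THF/pyridine at 0 °C, followed in the same flask by Ac2O/DMAP, releases 8 and acetylates it at once, so the fallback comes back to the route at 9.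

**Further compounds**
F1 | step 8 | 1-[(3R,4S)-3,4-dihydroxy-2,2-dimethyl-7-(triisopropylsilyloxy)chroman-6-yl]ethan-1-one | CC(=O)c1cc2[C@H](O)[C@@H](O)C(C)(C)Oc2cc1O[Si](C(C)C)(C(C)C)C(C)C
F2 | step 8 | 1-[(3R,4S)-4-(tert-butyldimethylsilyloxy)-3-hydroxy-2,2-dimethyl-7-(triisopropylsilyloxy)chroman-6-yl]ethan-1-one | CC(=O)c1cc2[C@H](O[Si](C)(C)C(C)(C)C)[C@@H](O)C(C)(C)Oc2cc1O[Si](C(C)C)(C(C)C)C(C)C
F3 | step 8 | 1-[(2R,3S)-3-(tert-butyldimethylsilyloxy)-2-(prop-1-en-2-yl)-6-(triisopropylsilyloxy)-2,3-dihydro-1-benzofuran-5-yl]ethan-1-one | C=C(C)[C@H]1Oc2cc(O[Si](C(C)C)(C(C)C)C(C)C)c(C(C)=O)cc2[C@@H]1O[Si](C)(C)C(C)(C)C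
F4 | step 8 | 1-[(2R,3S)-3-hydroxy-2-(prop-1-en-2-yl)-6-(triisopropylsilyloxy)-2,3-dihydro-1-benzofuran-5-yl]ethan-1-one | C=C(C)[C@H]1Oc2cc(O[Si](C(C)C)(C(C)C)C(C)C)c(C(C)=O)cc2[C@@H]1O
F5 | step 7 | 1-[(3R,4S)-3,4-dihydroxy-2,2-dimethyl-7-(triisopropylsilyloxy)chroman-6-yl]ethan-1-one | CC(=O)c1cc2[C@H](O)[C@@H](O)C(C)(C)Oc2cc1O[Si](C(C)C)(C(C)C)C(C)C
F6 | step 5 | tert-butyldimethylsilyl (Z)-4-(tert-butyldimethylsilyloxy)-2-methylbut-2-enoate | CC(C)(C)[Si](C)(C)OC(=O)/C(C)=C\CO[Si](C)(C)C(C)(C)C
F7 | step 5 | (Z)-4-(tert-butyldimethylsilyloxy)-2-methylbut-2-enoic acid | OC(=O)/C(C)=C\CO[Si](C)(C)C(C)(C)C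
F8 | step 5 | 4-methoxybenzyl (Z)-4-(tert-butyldimethylsilyloxy)-2-methylbut-2-enoate | COc1ccc(COC(=O)/C(C)=C\CO[Si](C)(C)C(C)(C)C)cc1
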